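The aryltetralin is taken apart at its symmetrically 6,7-dioxygenated benzene ring A (C4a, C5, C6, C7, C8, C8a), which is fused to ring B. One cobalt-mediated alkyne cyclotrimerisation forges C4a–C8a, C5–C6 and C7–C8, so ring B closes and ring A is born aromatic in a single operation. The precursor is the open-chain 1,7-diyne 20, which already holds the C1–C3 stereotriad (C1 from a chiral catalyst, C2 from an auxiliary, C3 from a trans-lactone alkylation) and has all four hydroxyls masked as benzyl ethers. Its partner, a diboryl alkyne, brings C6 and C7 with boron as the handle for the two methoxy groups. Oxidation, methylation and one hydrogenolysis finish the synthesis.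

Key step: step 10

Assumptions: compounds 15 and 21 are taken as commercial; in step 2 the ligand antipode that delivers (S)-5 is used (written here as (R); its mirror image is used if it gives the other hand); all tetralins are numbered as in the target (C1 carries the aryl group).

Step 1
Reactants: 1 3,4-bis(benzyloxy)benzaldehyde; 2 Meldrum's acid (2,2-dimethyl-1,3-dioxane-4,6-dione)
Product: 3 5-[3,4-bis(benzyloxy)benzylidene]-2,2-dimethyl-1,3-dioxane-4,6-dione
Conditions: pyrrolidine (cat.), AcOH (cat.), PhMe, 50 °C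
Reagents that add atoms: none
Why: Knoevenagel condensation of an aromatic aldehyde with the strongly C–H acidic Meldrum's acid is reliable, and the arylidene product should crystallise from the mixture.

Step 2
Reactants: 3 5-[3,4-bis(benzyloxy)benzylidene]-2,2-dimethyl-1,3-dioxane-4,6-dione; 4 trimethylsilylacetylene
Product: 5 (S)-5-{1-[3,4-bis(benzyloxy)phenyl]-3-(trimethylsilyl)prop-2-yn-1-yl}-2,2-dimethyl-1,3-dioxane-4,6-dione
Conditions: [Rh(OAc)(C2H4)2]2 (2.5 mol %), (R)-3,5-Xyl-MeO-BIPHEP (5.5 mol %), 4 (3 equiv), 1,4-dioxane, rt → 60 °C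
Reagents that add atoms: none
Why: In this rhodium-catalysed enantioselective conjugate alkynylation of a 5-benzylidene Meldrum's acid, the rhodium acetylide adds 1,4 to the doubly activated alkene and the C2-symmetric bisphosphine selects the face, which sets the future C1.

Step 3
Reactants: 5 (S)-5-{1-[3,4-bis(benzyloxy)phenyl]-3-(trimethylsilyl)prop-2-yn-1-yl}-2,2-dimethyl-1,3-dioxane-4,6-dione
Product: 6 (S)-3-[3,4-bis(benzyloxy)phenyl]-5-(trimethylsilyl)pent-4-ynoic acid
Conditions: DMF/H2O (10:1), 100 °C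
Reagents that add atoms: water, O
Why: Hydrolytic opening of the monosubstituted Meldrum's acid and malonic acid decarboxylation occur on heating in wet DMF, and the stereocentre, β to the carboxyl group, is not touched.

Step 4
Reactants: 6 (S)-3-[3,4-bis(benzyloxy)phenyl]-5-(trimethylsilyl)pent-4-ynoic acid; 7 (S)-4-benzyl-1,3-oxazolidin-2-one
Product: 9 (S)-4-benzyl-3-{(S)-3-[3,4-bis(benzyloxy)phenyl]-5-(trimethylsilyl)pent-4-ynoyl}-1,3-oxazolidin-2-one, via mixed pivalic anhydride 8 (not isolated)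
Conditions: PivCl, Et3N, THF, −20 °C; then 7, LiCl, −20 °C → rt
Reagents that add atoms: none
Why: N-acylation of the oxazolidinone auxiliary through the mixed pivalic anhydride with LiCl and Et3N is a standard mild amide-type coupling that needs no strong base.

Step 5
Reactants: 9 (S)-4-benzyl-3-{(S)-3-[3,4-bis(benzyloxy)phenyl]-5-(trimethylsilyl)pent-4-ynoyl}-1,3-oxazolidin-2-one; 10 tert-butyl bromoacetate
Product: 12 tert-butyl (3S,4S)-3-{[(S)-4-benzyl-2-oxo-1,3-oxazolidin-3-yl]carbonyl}-4-[3,4-bis(benzyloxy)phenyl]-6-(trimethylsilyl)hex-5-ynoate, via sodium enolate 11 (not isolated)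
Conditions: NaN(SiMe3)2, THF, −78 °C; then 10, −78 → −40 °C
Reagents that add atoms: none
Why: In this Evans alkylation the chelated (Z)-sodium enolate is attacked by the reactive α-bromo ester on the face away from the 4-benzyl group, which sets the future C2 under auxiliary control and turns any minor C1 enantiomer into a separable diastereomer.

Step 6
Reactants: 12 tert-butyl (3S,4S)-3-{[(S)-4-benzyl-2-oxo-1,3-oxazolidin-3-yl]carbonyl}-4-[3,4-bis(benzyloxy)phenyl]-6-(trimethylsilyl)hex-5-ynoate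
Product: 14 (S)-4-{(S)-1-[3,4-bis(benzyloxy)phenyl]-3-(trimethylsilyl)prop-2-yn-1-yl}oxolan-2-one, via hydroxy ester 13 (not isolated)
Conditions: LiBH4, MeOH (1 equiv), THF, 0 °C; work-up; then TsOH·H2O (cat.), PhMe, 70 °C
Reagents that add atoms: none
Why: Reductive cleavage of the N-acyl oxazolidinone with LiBH4 spares the tert-butyl ester, and the γ-hydroxy ester then lactonises by acid-catalysed intramolecular transesterification without touching either stereocentre.

Step 7
Reactants: 14 (S)-4-{(S)-1-[3,4-bis(benzyloxy)phenyl]-3-(trimethylsilyl)prop-2-yn-1-yl}oxolan-2-one; 15 3-bromo-1-(trimethylsilyl)prop-1-yne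
Product: 17 (3R,4R)-4-{(S)-1-[3,4-bis(benzyloxy)phenyl]-3-(trimethylsilyl)prop-2-yn-1-yl}-3-[3-(trimethylsilyl)prop-2-yn-1-yl]oxolan-2-one, via lithium enolate 16 (not isolated)
Conditions: LiN(SiMe3)2, THF, −78 °C; then 15, −78 → −30 °C
Reagents that add atoms: none
Why: In this diastereoselective alkylation of a β-substituted γ-butyrolactone enolate the propargylic bromide approaches anti to the bulky ring substituent, so the future C3 is set trans to the group at the future C2 by substrate control, the classical route to trans-disubstituted lignan lactones.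

Step 8
Reactants: 17 (3R,4R)-4-{(S)-1-[3,4-bis(benzyloxy)phenyl]-3-(trimethylsilyl)prop-2-yn-1-yl}-3-[3-(trimethylsilyl)prop-2-yn-1-yl]oxolan-2-one
Product: 19 (2R,3R)-2-{(R)-1-[3,4-bis(benzyloxy)phenyl]prop-2-yn-1-yl}-3-(prop-2-yn-1-yl)butane-1,4-diol, via bis-silyl diol 18 (not isolated)
Conditions: LiAlH4, THF, 0 °C; work-up; then K2CO3 (0.3 equiv), MeOH, 0 °C → rt
Reagents that add atoms: none
Why: Hydride reduction opens the lactone to the 1,4-diol without touching the isolated silylalkynes, and mild base-catalysed methanolysis (protodesilylation) frees both alkyne termini; the descriptor at the aryl-bearing carbon changes from S to R only because aryl outranks ethynyl but not silylethynyl.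

Step 9
Reactants: 19 (2R,3R)-2-{(R)-1-[3,4-bis(benzyloxy)phenyl]prop-2-yn-1-yl}-3-(prop-2-yn-1-yl)butane-1,4-diol
Product: 20 (3R,4R,5R)-3-[3,4-bis(benzyloxy)phenyl]-4,5-bis[(benzyloxy)methyl]octa-1,7-diyne
Conditions: BnOC(=NH)CCl3 (3 equiv), TfOH (cat.), CH2Cl2/cyclohexane, 0 °C → rt
Reagents that add atoms: benzyl 2,2,2-trichloroacetimidate, N=C(OCc1ccccc1)C(Cl)(Cl)Cl
Why: Acid-catalysed O-benzylation with the trichloroacetimidate protects both primary alcohols without base, so the benzylic and propargylic C–H at the aryl-bearing carbon cannot be removed and isomerise to an allene.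

Step 10
Reactants: 20 (3R,4R,5R)-3-[3,4-bis(benzyloxy)phenyl]-4,5-bis[(benzyloxy)methyl]octa-1,7-diyne; 21 bis(pinacolboryl)acetylene (1,2-bis(4,4,5,5-tetramethyl-1,3,2-dioxaborolan-2-yl)ethyne)
Product: 22 (1S,2R,3R)-1-[3,4-bis(benzyloxy)phenyl]-2,3-bis[(benzyloxy)methyl]-6,7-bis(4,4,5,5-tetramethyl-1,3,2-dioxaborolan-2-yl)-1,2,3,4-tetrahydronaphthalene
Conditions: CpCo(CO)2 (20 mol %), 21 (3 equiv), dry degassed xylenes, reflux, hν (visible lamp), 20 added by syringe pump over 10 h
Reagents that add atoms: none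
Why: The CpCo fragment, freed from CpCo(CO)2 by heat and light, couples the two terminal alkynes of 20 oxidatively to a bicyclic cobaltacyclopentadiene, takes up the diboryl alkyne 21 and releases the arene by reductive elimination; the closest known reaction type is the CpCo(CO)2-mediated [2+2+2] cocyclisation of α,ω-diynes with silyl- or boryl-substituted alkynes. Ring B, a six-membered carbocycle, closes in the oxidative coupling, which joins the two inner alkyne carbons as C4a–C8a across the C1–C4 tether. Ring A closes when 21 inserts into the metallacycle and cobalt is eliminated, which forms C5–C6 and C7–C8 and gives the benzene ring directly. No stereocentre is created, and the conditions are neutral and free of base and acid, so the C1–C3 triad of 20 should pass unchanged into 22. The selectivity needed is cross- over self-cyclotrimerisation: 21 is too hindered to trimerise alone, the tether of 20 (all three substituents equatorial in the forming ring) makes metallacycle formation intramolecular, slow addition keeps free diyne scarce, and the symmetry of 21 leaves no regiochemical question. The benzyl ethers keep hydroxyl groups away from the protolytically labile alkynyl–boron bonds of 21.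

Step 11
Reactants: 22 (1S,2R,3R)-1-[3,4-bis(benzyloxy)phenyl]-2,3-bis[(benzyloxy)methyl]-6,7-bis(4,4,5,5-tetramethyl-1,3,2-dioxaborolan-2-yl)-1,2,3,4-tetrahydronaphthalene
Product: 24 (1S,2R,3R)-1-[3,4-bis(benzyloxy)phenyl]-2,3-bis[(benzyloxy)methyl]-6,7-dimethoxy-1,2,3,4-tetrahydronaphthalene, via catechol 23 (not isolated)
Conditions: NaBO3·4H2O, THF/H2O, rt; work-up under argon; then MeI, K2CO3, acetone, 50 °C
Reagents that add atoms: sodium perborate, [Na+].[O-]B1OO1; iodomethane, CI
Why: Perborate oxidation of the arylboronic esters (1,2-shift of aryl from boron to oxygen) turns both C–B bonds into phenols, and the air-sensitive catechol is methylated at once by Williamson etherification, to which benzyl ethers are inert.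

Step 12
Reactants: 24 (1S,2R,3R)-1-[3,4-bis(benzyloxy)phenyl]-2,3-bis[(benzyloxy)methyl]-6,7-dimethoxy-1,2,3,4-tetrahydronaphthalene
Product: 25 4-[(1S,2R,3R)-2,3-bis(hydroxymethyl)-6,7-dimethoxy-1,2,3,4-tetrahydronaphthalen-1-yl]benzene-1,2-diol
Conditions: H2 (1 atm), 10% Pd/C, EtOAc/MeOH, rt
Reagents that add atoms: none
Why: Catalytic hydrogenolysis cleaves the two aryl and the two alkyl benzyl ethers in one operation, while the methyl ethers, the arenes and the three stereocentres are unaffected.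

Compound list

1 | 3,4-bis(benzyloxy)benzaldehyde | O=Cc1ccc(OCc2ccccc2)c(OCc2ccccc2)c1 | starting material
2 | Meldrum's acid | CC1(C)OC(=O)CC(=O)O1 | starting material
3 | 5-[3,4-bis(benzyloxy)benzylidene]-2,2-dimethyl-1,3-dioxane-4,6-dione | CC1(C)OC(=O)C(=Cc2ccc(OCc3ccccc3)c(OCc3ccccc3)c2)C(=O)O1 | intermediate
4 | trimethylsilylacetylene | C#C[Si](C)(C)C | starting material
5 | (S)-5-{1-[3,4-bis(benzyloxy)phenyl]-3-(trimethylsilyl)prop-2-yn-1-yl}-2,2-dimethyl-1,3-dioxane-4,6-dione | C[Si](C)(C)C#C[C@H](c1ccc(OCc2ccccc2)c(OCc2ccccc2)c1)C1C(=O)OC(C)(C)OC1=O | intermediate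
6 | (S)-3-[3,4-bis(benzyloxy)phenyl]-5-(trimethylsilyl)pent-4-ynoic acid | C[Si](C)(C)C#C[C@H](c1ccc(OCc2ccccc2)c(OCc2ccccc2)c1)CC(=O)O | intermediate
7 | (S)-4-benzyl-1,3-oxazolidin-2-one | O=C1N[C@@H](Cc2ccccc2)CO1 | starting material
8 | mixed anhydride of acid 6 with pivalic acid | C[Si](C)(C)C#C[C@H](c1ccc(OCc2ccccc2)c(OCc2ccccc2)c1)CC(=O)OC(=O)C(C)(C)C | intermediate
9 | (S)-4-benzyl-3-{(S)-3-[3,4-bis(benzyloxy)phenyl]-5-(trimethylsilyl)pent-4-ynoyl}-1,3-oxazolidin-2-one | C[Si](C)(C)C#C[C@H](c1ccc(OCc2ccccc2)c(OCc2ccccc2)c1)CC(=O)N1[C@@H](Cc2ccccc2)COC1=O | intermediate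
10 | tert-butyl bromoacetate | CC(C)(C)OC(=O)CBr | starting material
11 | sodium (Z)-enolate of imide 9 | C[Si](C)(C)C#C[C@H](c1ccc(OCc2ccccc2)c(OCc2ccccc2)c1)/C=C(\[O-])N1[C@@H](Cc2ccccc2)COC1=O.[Na+] | intermediate
12 | tert-butyl (3S,4S)-3-{[(S)-4-benzyl-2-oxo-1,3-oxazolidin-3-yl]carbonyl}-4-[3,4-bis(benzyloxy)phenyl]-6-(trimethylsilyl)hex-5-ynoate | C[Si](C)(C)C#C[C@H](c1ccc(OCc2ccccc2)c(OCc2ccccc2)c1)[C@@H](C(=O)N1[C@@H](Cc2ccccc2)COC1=O)CC(=O)OC(C)(C)C | intermediate
13 | tert-butyl (3S,4S)-4-[3,4-bis(benzyloxy)phenyl]-3-(hydroxymethyl)-6-(trimethylsilyl)hex-5-ynoate | C[Si](C)(C)C#C[C@H](c1ccc(OCc2ccccc2)c(OCc2ccccc2)c1)[C@@H](CO)CC(=O)OC(C)(C)C | intermediate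
14 | (S)-4-{(S)-1-[3,4-bis(benzyloxy)phenyl]-3-(trimethylsilyl)prop-2-yn-1-yl}oxolan-2-one | C[Si](C)(C)C#C[C@H](c1ccc(OCc2ccccc2)c(OCc2ccccc2)c1)[C@H]1COC(=O)C1 | intermediate
15 | 3-bromo-1-(trimethylsilyl)prop-1-yne | C[Si](C)(C)C#CCBr | starting material
16 | lithium enolate of lactone 14 | C[Si](C)(C)C#C[C@H](c1ccc(OCc2ccccc2)c(OCc2ccccc2)c1)[C@H]1COC([O-])=C1.[Li+] | intermediate
17 | (3R,4R)-4-{(S)-1-[3,4-bis(benzyloxy)phenyl]-3-(trimethylsilyl)prop-2-yn-1-yl}-3-[3-(trimethylsilyl)prop-2-yn-1-yl]oxolan-2-one | C[Si](C)(C)C#C[C@H](c1ccc(OCc2ccccc2)c(OCc2ccccc2)c1)[C@H]1COC(=O)[C@@H]1CC#C[Si](C)(C)C | intermediate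
18 | (2R,3R)-2-{(S)-1-[3,4-bis(benzyloxy)phenyl]-3-(trimethylsilyl)prop-2-yn-1-yl}-3-[3-(trimethylsilyl)prop-2-yn-1-yl]butane-1,4-diol | C[Si](C)(C)C#C[C@H](c1ccc(OCc2ccccc2)c(OCc2ccccc2)c1)[C@@H](CO)[C@H](CO)CC#C[Si](C)(C)C | intermediate
19 | (2R,3R)-2-{(R)-1-[3,4-bis(benzyloxy)phenyl]prop-2-yn-1-yl}-3-(prop-2-yn-1-yl)butane-1,4-diol | C#C[C@H](c1ccc(OCc2ccccc2)c(OCc2ccccc2)c1)[C@@H](CO)[C@H](CO)CC#C | intermediate
20 | (3R,4R,5R)-3-[3,4-bis(benzyloxy)phenyl]-4,5-bis[(benzyloxy)methyl]octa-1,7-diyne | C#C[C@H](c1ccc(OCc2ccccc2)c(OCc2ccccc2)c1)[C@@H](COCc1ccccc1)[C@H](COCc1ccccc1)CC#C | intermediate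
21 | bis(pinacolboryl)acetylene | CC1(C)OB(OC1(C)C)C#CB1OC(C)(C)C(C)(C)O1 | starting material
22 | (1S,2R,3R)-1-[3,4-bis(benzyloxy)phenyl]-2,3-bis[(benzyloxy)methyl]-6,7-bis(4,4,5,5-tetramethyl-1,3,2-dioxaborolan-2-yl)-1,2,3,4-tetrahydronaphthalene | CC1(C)OB(OC1(C)C)c1cc2c(cc1B1OC(C)(C)C(C)(C)O1)[C@H](c1ccc(OCc3ccccc3)c(OCc3ccccc3)c1)[C@@H](COCc1ccccc1)[C@H](COCc1ccccc1)C2 | intermediate
23 | (1S,2R,3R)-1-[3,4-bis(benzyloxy)phenyl]-2,3-bis[(benzyloxy)methyl]-1,2,3,4-tetrahydronaphthalene-6,7-diol | Oc1cc2c(cc1O)[C@H](c1ccc(OCc3ccccc3)c(OCc3ccccc3)c1)[C@@H](COCc1ccccc1)[C@H](COCc1ccccc1)C2 | intermediate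
24 | (1S,2R,3R)-1-[3,4-bis(benzyloxy)phenyl]-2,3-bis[(benzyloxy)methyl]-6,7-dimethoxy-1,2,3,4-tetrahydronaphthalene | COc1cc2c(cc1OC)[C@H](c1ccc(OCc3ccccc3)c(OCc3ccccc3)c1)[C@@H](COCc1ccccc1)[C@H](COCc1ccccc1)C2 | intermediate
25 | 4-[(1S,2R,3R)-2,3-bis(hydroxymethyl)-6,7-dimethoxy-1,2,3,4-tetrahydronaphthalen-1-yl]benzene-1,2-diol | COc1cc2c(cc1OC)[C@H](c1ccc(O)c(O)c1)[C@@H](CO)[C@H](CO)C2 | target

Total step count: 12. Longest linear sequence: 12 steps (from 1 and 2 to 25); all other inputs are commercial.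

Steps most likely to fail

Step 10. The diyne may condense with itself faster than the cobaltacycle captures the hindered diboryl alkyne, or moisture may cleave the alkynyl–boron bonds before insertion. The fallback sets out from 20 and returns at 23; it uses a small terminal boryl alkyne and adds the second oxygen afterwards. Diyne 20 and commercial 2-ethynyl-4,4,5,5-tetramethyl-1,3,2-dioxaborolane are cyclotrimerised with Cp*RuCl(cod) in 1,2-dichloroethane at room temperature, the known ruthenium-catalysed cycloaddition of α,ω-diynes with alkynylboronates, in which the monoalkyne does not trimerise alone. This should give two regioisomeric monoboronates, the 6-boryl tetralin F1 and the 7-boryl tetralin F2, which are not separated. Oxidation with NaBO3·4H2O gives the 6-hydroxy tetralin F3 and the 7-hydroxy tetralin F4. IBX in DMF oxidises each phenol at its unhindered ortho carbon (C7 in F3, C6 in F4), so both converge on the same ortho-quinone F5, which is reduced in the same flask with Na2S2O4 to catechol 23. Catechol 23 is then methylated as in the second operation of step 11.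

Step 2. Addition to the electron-rich, less electrophilic arylidene may be slow, facial selectivity may be poor, or the alkyne may dimerise instead. The fallback sets out from 3 and returns at 9; it sets the future C1 by separating diastereomers instead of by catalysis. Trimethylsilylethynylmagnesium bromide (from 4 and EtMgBr) adds to 3 in THF at 0 °C without catalyst to give the racemic adduct F6. Hydrolysis and decarboxylation as in step 3 give the racemic acid F7. Acylation of auxiliary 7 as in step 4 gives imide 9 together with its epimer at the aryl-bearing carbon, the (R)-configured imide F8. The two diastereomers are separated by crystallisation or chromatography and the route continues from 9.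

Step 9. The benzyl cation equivalent may alkylate the electron-rich dialkoxyarene on carbon, or etherification may stop at the mono-ether. The fallback sets out from 18 and returns at 20; it changes the mechanism to SN2 etherification and moves it before desilylation. Diol 18 is isolated after the LiAlH4 reduction of step 8 and treated with NaH, BnBr and Bu4NI in THF at 0 °C, which should give the bis-silyl tetrabenzyl diyne F9 while both alkyne termini are still capped. K2CO3 in MeOH then removes both silyl groups to give 20. The optical purity at the aryl-bearing carbon would be checked before the material is carried on.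

Further compounds

F1 | step 10 | (1S,2R,3R)-1-[3,4-bis(benzyloxy)phenyl]-2,3-bis[(benzyloxy)methyl]-6-(4,4,5,5-tetramethyl-1,3,2-dioxaborolan-2-yl)-1,2,3,4-tetrahydronaphthalene | CC1(C)OB(OC1(C)C)c1cc2c(cc1)[C@H](c1ccc(OCc3ccccc3)c(OCc3ccccc3)c1)[C@@H](COCc1ccccc1)[C@H](COCc1ccccc1)C2
F2 | step 10 | (1S,2R,3R)-1-[3,4-bis(benzyloxy)phenyl]-2,3-bis[(benzyloxy)methyl]-7-(4,4,5,5-tetramethyl-1,3,2-dioxaborolan-2-yl)-1,2,3,4-tetrahydronaphthalene | c1cc2c(cc1B1OC(C)(C)C(C)(C)O1)[C@H](c1ccc(OCc3ccccc3)c(OCc3ccccc3)c1)[C@@H](COCc1ccccc1)[C@H](COCc1ccccc1)C2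
F3 | step 10 | (1S,2R,3R)-1-[3,4-bis(benzyloxy)phenyl]-2,3-bis[(benzyloxy)methyl]-1,2,3,4-tetrahydronaphthalen-6-ol | Oc1cc2c(cc1)[C@H](c1ccc(OCc3ccccc3)c(OCc3ccccc3)c1)[C@@H](COCc1ccccc1)[C@H](COCc1ccccc1)C2
F4 | step 10 | (1S,2R,3R)-1-[3,4-bis(benzyloxy)phenyl]-2,3-bis[(benzyloxy)methyl]-1,2,3,4-tetrahydronaphthalen-7-ol | c1cc2c(cc1O)[C@H](c1ccc(OCc3ccccc3)c(OCc3ccccc3)c1)[C@@H](COCc1ccccc1)[C@H](COCc1ccccc1)C2
F5 | step 10 | (1S,2R,3R)-1-[3,4-bis(benzyloxy)phenyl]-2,3-bis[(benzyloxy)methyl]-1,2,3,4-tetrahydronaphthalene-6,7-dione | O=C1C=C2C(=CC1=O)[C@H](c1ccc(OCc3ccccc3)c(OCc3ccccc3)c1)[C@@H](COCc1ccccc1)[C@H](COCc1ccccc1)C2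
F6 | step 2 | racemic 5-{1-[3,4-bis(benzyloxy)phenyl]-3-(trimethylsilyl)prop-2-yn-1-yl}-2,2-dimethyl-1,3-dioxane-4,6-dione | C[Si](C)(C)C#CC(c1ccc(OCc2ccccc2)c(OCc2ccccc2)c1)C1C(=O)OC(C)(C)OC1=O
F7 | step 2 | racemic 3-[3,4-bis(benzyloxy)phenyl]-5-(trimethylsilyl)pent-4-ynoic acid | C[Si](C)(C)C#CC(c1ccc(OCc2ccccc2)c(OCc2ccccc2)c1)CC(=O)O
F8 | step 2 | (S)-4-benzyl-3-{(R)-3-[3,4-bis(benzyloxy)phenyl]-5-(trimethylsilyl)pent-4-ynoyl}-1,3-oxazolidin-2-one | C[Si](C)(C)C#C[C@@H](c1ccc(OCc2ccccc2)c(OCc2ccccc2)c1)CC(=O)N1[C@@H](Cc2ccccc2)COC1=O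
F9 | step 9 | (3S,4R,5R)-3-[3,4-bis(benzyloxy)phenyl]-4,5-bis[(benzyloxy)methyl]-1,8-bis(trimethylsilyl)octa-1,7-diyne | C[Si](C)(C)C#C[C@H](c1ccc(OCc2ccccc2)c(OCc2ccccc2)c1)[C@@H](COCc1ccccc1)[C@H](COCc1ccccc1)CC#C[Si](C)(C)C
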